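**Plan**

1. Retrosynthetic cuts, in this order: the C6–CH2(prenyl) bond at the quaternary carbon (which returns the cyclohexadienone to a phloroglucinol ring), the C2–C3 bond of the cis-2,3-dimethyl-dihydropyranone ring, the C8–CH(Ph) bond, the C6–CH2(cyclobutyl) bond, and the cyclobutane back to verbenone.
2. Enabling feature: C2–C3 lies between the ring oxygen O1 (on C8a) and the C4 carbonyl (on C4a). C3 can therefore be a metal carbene made from a 2-diazopropanoyl group, and C2 the methylene carbon of an O-ethyl group on the neighbouring ring carbon, its C–H bond activated by O1.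
3. Forward order: flopropione is converted into its 2-O-ethyl ether; the benzene ring then receives the cyclobutylmethyl group (reductive alkylation) and the CH(Ph)CH2CO unit, closed as a temporary six-membered lactone ring. Diazo transfer and carbene C–H insertion close the pyranone ring; lactone hydrolysis and dearomative C-prenylation create the cyclohexadienone ring last.
4. Stereochemistry: the cyclobutane centres come from (1S,5S)-verbenone and the benzylic centre from iminium catalysis. C2 and C3 (cis, 2R,3S) are set together in the insertion step under a chiral dirhodium prolinate, and the quaternary carbon by a ligand-controlled palladium allylic dearomatization.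
5. Temporary helpers: the lactone ring (masks the acid and the C7 oxygen), a tert-butyl carbonate on the C5 oxygen, two MOM ethers and the diazo group; all are removed or consumed. The base-labile cis-chromanone meets hydroxide only in the last step, as its phenolate.

Key step: step 13

Assumption: the target is an enolised β-triketone whose tautomers interconvert freely, so the route delivers the tautomeric system and no step is needed to fix the enol drawn (C4–OH, C5=O, C7=O).

**Route**

Step 1
Reactants: 1 (1S,5S)-(−)-verbenone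
Product: 3 (1S,3R)-3-acetyl-2,2-dimethylcyclobutane-1-carboxylic acid (cis-pinononic acid), via cyclobutyl α-keto acid 2 (not isolated)
Conditions: RuCl3·xH2O (2 mol %), NaIO4 (4.2 equiv), CCl4/MeCN/H2O, rt
Reagents that add atoms: sodium periodate, [Na+].[O-]I(=O)(=O)=O (oxygen atoms, delivered through RuO4)
Why: RuO4 formed in situ cleaves the enone C=C bond and the resulting α-keto acid is decarboxylated oxidatively (Sharpless-type oxidative cleavage, known for verbenone); the two bridgehead stereocentres are untouched and become C1 and C3 of the cis-cyclobutane.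

Step 2
Reactants: 3 cis-pinononic acid
Product: 4 (1S,3S)-2,2-dimethyl-3-(prop-1-en-2-yl)cyclobutane-1-carboxylic acid
Conditions: Ph3PCH3Br (2.2 equiv), KOtBu (3.2 equiv), THF, 0 °C to rt; then aq. HCl
Reagents that add atoms: methylenetriphenylphosphorane (from Ph3PCH3Br and KOtBu), C=P(c1ccccc1)(c1ccccc1)c1ccccc1
Why: Wittig methylenation of the methyl ketone on the carboxylate salt should proceed without epimerization, because the ring α-CH is hindered by the adjacent quaternary carbon and the cis-1,3 arrangement is the more stable one.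

Step 3
Reactants: 4 isopropenyl acid
Product: 5 [(1S,3S)-2,2-dimethyl-3-(prop-1-en-2-yl)cyclobutyl]methanol
Conditions: LiAlH4, THF, 0 °C to rt; H2O work-up
Reagents that add atoms: none
Why: hydride reduction of the carboxylic acid to the primary alcohol leaves the isolated alkene and both stereocentres untouched.

Step 4
Reactants: 5 cyclobutylmethanol
Product: 6 (1S,3S)-2,2-dimethyl-3-(prop-1-en-2-yl)cyclobutane-1-carbaldehyde
Conditions: Dess–Martin periodinane, CH2Cl2, 0 °C to rt
Reagents that add atoms: none
Why: Dess–Martin oxidation is neutral and stops at the aldehyde, so the α-stereocentre should not epimerize and the alkene is inert.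

Step 5
Reactants: 7 flopropione [1-(2,4,6-trihydroxyphenyl)propan-1-one]
Product: 8 1-[2-hydroxy-4,6-bis(methoxymethoxy)phenyl]propan-1-one
Conditions: MOMCl (2.1 equiv), i-Pr2NEt, CH2Cl2, 0 °C to rt
Reagents that add atoms: chloromethyl methyl ether, COCCl
Why: acetal protection stops after two hydroxyls because the last one is locked in the hydrogen bond to the ketone, the usual selectivity of acylphloroglucinols.

Step 6
Reactants: 8 bis-MOM ether
Product: 9 1-[2-ethoxy-4,6-bis(methoxymethoxy)phenyl]propan-1-one
Conditions: EtI, K2CO3, DMF, 50 °C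
Reagents that add atoms: iodoethane, CCI
Why: Williamson ethylation of the remaining chelated phenol under slightly forcing conditions installs the ethyl group whose methylene carbon becomes C2.

Step 7
Reactants: 9 ethyl ether
Product: 10 1-(2-ethoxy-4,6-dihydroxyphenyl)propan-1-one
Conditions: 3 M HCl, MeOH, 50 °C
Reagents that add atoms: none
Why: acid-catalysed acetal exchange removes both MOM groups while the aryl ethyl ether and the ketone are stable.

Step 8
Reactants: 10 ethoxy-dihydroxy ketone; 6 cyclobutane carbaldehyde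
Product: 12 1-[6-ethoxy-2,4-dihydroxy-3-{[(1R,3S)-2,2-dimethyl-3-(prop-1-en-2-yl)cyclobutyl]methyl}phenyl]propan-1-one, via ortho-quinone methide 11 (not isolated)
Conditions: Hantzsch ester (1.2 equiv), L-proline (20 mol %), CH2Cl2, rt
Reagents that add atoms: none
Why: Knoevenagel-type condensation at the ring carbon flanked by the two free hydroxyls (the most nucleophilic, 1,3-dione-like position) gives an ortho-quinone methide that the Hantzsch ester reduces in situ (organocatalytic three-component reductive alkylation); no new stereocentre is formed and those of the cyclobutane are not involved.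

Step 9
Reactants: 12 C-alkylated ketone; 13 (E)-cinnamaldehyde
Product: 14 1-[(4S)-5-ethoxy-2,7-dihydroxy-8-{[(1R,3S)-2,2-dimethyl-3-(prop-1-en-2-yl)cyclobutyl]methyl}-4-phenyl-3,4-dihydro-2H-chromen-6-yl]propan-1-one (lactol)
Conditions: (S)-α,α-diphenylprolinol trimethylsilyl ether (20 mol %), PhCO2H (20 mol %), toluene, 0 °C to rt
Reagents that add atoms: none
Why: iminium-catalysed Friedel–Crafts-type conjugate addition of the phenol through its only free ring carbon, followed by hemiacetal closure onto the adjacent hydroxyl, fixes the regiochemistry; attack on the iminium face not shielded by the CPh2OSiMe3 group should give the 4S centre.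

Step 10
Reactants: 14 lactol
Product: 15 (4S)-5-ethoxy-7-hydroxy-8-{[(1R,3S)-2,2-dimethyl-3-(prop-1-en-2-yl)cyclobutyl]methyl}-4-phenyl-6-propanoyl-3,4-dihydro-2H-chromen-2-one
Conditions: Ag2CO3 on Celite (3 equiv), toluene, reflux
Reagents that add atoms: none
Why: Fétizon oxidation converts lactols into lactones under neutral conditions that spare the phenol, the alkene and the benzylic centre; the lactone ring now masks both the acid and the C7 oxygen.

Step 11
Reactants: 15 hydroxy lactone
Product: 16 tert-butyl (4S)-5-ethoxy-8-{[(1R,3S)-2,2-dimethyl-3-(prop-1-en-2-yl)cyclobutyl]methyl}-2-oxo-4-phenyl-6-propanoyl-3,4-dihydro-2H-chromen-7-yl carbonate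
Conditions: Boc2O (1.5 equiv), DMAP (10 mol %), MeCN, rt
Reagents that add atoms: di-tert-butyl dicarbonate, CC(C)(C)OC(=O)OC(=O)OC(C)(C)C
Why: DMAP-catalysed carbonate formation caps the last phenol, which would otherwise trap the carbene by O–H insertion; the carbonate has no C–H bond α to oxygen and is cleaved later by hydroxide.

Step 12
Reactants: 16 carbonate ketone
Product: 18 tert-butyl (4S)-6-(2-diazopropanoyl)-5-ethoxy-8-{[(1R,3S)-2,2-dimethyl-3-(prop-1-en-2-yl)cyclobutyl]methyl}-2-oxo-4-phenyl-3,4-dihydro-2H-chromen-7-yl carbonate, via α-trifluoroacetyl ketone 17 (not isolated)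
Conditions: LiN(SiMe3)2 (1.1 equiv), THF, −78 °C; CF3CO2CH2CF3, −78 °C; cold aq. HCl work-up; then 4-acetamidobenzenesulfonyl azide, Et3N, H2O (1 equiv), MeCN, rt
Reagents that add atoms: 4-acetamidobenzenesulfonyl azide, CC(=O)Nc1ccc(cc1)S(=O)(=O)N=[N+]=[N-] (the two nitrogen atoms); 2,2,2-trifluoroethyl trifluoroacetate, O=C(OCC(F)(F)F)C(F)(F)F (the CF3CO group of 17 only)
Why: detrifluoroacetylative diazo transfer (Danheiser variant of the Regitz reaction) relies on kinetic enolization of the ketone CH2 (more acidic than the lactone CH2), C-trifluoroacetylation at −78 °C before the enolate can attack the hindered carbonate, and diazo transfer with loss of the trifluoroacetyl group.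

Step 13
Reactants: 18 diazo ketone
Product: 19 tert-butyl (2R,3S,10S)-6-{[(1R,3S)-2,2-dimethyl-3-(prop-1-en-2-yl)cyclobutyl]methyl}-2,3-dimethyl-4,8-dioxo-10-phenyl-3,4,9,10-tetrahydro-2H,8H-pyrano[2,3-f]chromen-5-yl carbonate
Conditions: Rh2[N-(phenylsulfonyl)prolinate]4 (2 mol %, enantiomer chosen for 19), CH2Cl2, 0 °C, slow addition of 18
Reagents that add atoms: none
Why: Loss of N2 at the dirhodium core gives an electrophilic carbene at C3, which inserts in a concerted three-centre, hydride-transfer-like transition state into one methylene C–H bond of the O-ethyl group, that bond being activated by the lone pair of the oxygen that becomes O1. The closest known reaction is the dirhodium-carboxylate-catalysed cyclization of 2-diazo-1-(2-alkoxyaryl)propan-1-ones to 2,3-disubstituted chroman-4-ones. The dihydropyranone ring closes as a six-membered ring by 1,6-insertion through a chair-like transition state (carbene carbon, C4, the two arene carbons, O1 and the methylene carbon), a mode that rhodium carboxylates favour over five-membered oxonium ylide formation when the migrating group would be a simple ethyl. C2 is set by the choice between the two diastereotopic methylene hydrogens, made by the chiral prolinate ligands and expected to be assisted by the neighbouring C10 phenyl, which holds the ethyl group on the opposite face of the arene; C3 is set in the same transition state, the insertion placing the two methyl groups cis under kinetic control. The step needs chemoselectivity for C–H insertion over 1,2-hydride shift to the vinyl ketone, O–H insertion and cyclopropanation, which the absence of any free hydroxyl (lactone and carbonate), the remoteness of the isopropenyl group, the low temperature and the slow addition should secure; it also needs the cis-2R,3S sense, for which the catalyst enantiomer is assigned by a test reaction with the substrate.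

Step 14
Reactants: 19 tricyclic chromanone lactone; 20 prenyl acetate (3-methylbut-2-en-1-yl acetate)
Product: 22 (3S)-3-[(2R,3S,6R)-6-{[(1R,3S)-2,2-dimethyl-3-(prop-1-en-2-yl)cyclobutyl]methyl}-4-hydroxy-2,3-dimethyl-6-(3-methylbut-2-en-1-yl)-5,7-dioxo-3,5,6,7-tetrahydro-2H-chromen-8-yl]-3-phenylpropanoic acid (CNP0328119.1), via trilithium salt 21 (not isolated)
Conditions: LiOH·H2O (5.5 equiv), degassed THF/H2O, 0 °C; then Pd2(dba)3·CHCl3 (2.5 mol %), (R,R)-N,N'-(cyclohexane-1,2-diyl)bis[2-(diphenylphosphino)benzamide] (7.5 mol %), 20 (1.1 equiv), 0 °C to rt; then 1 M HCl to pH 3 at 0 °C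
Reagents that add atoms: lithium hydroxide, [Li+].[OH-] (oxygen of the carboxyl group)
Why: hydroxide opens the aryl lactone and removes the aryl carbonate to give the phloroglucinolate 21, whose phenolate conjugation with the C4 carbonyl disfavours enolization at C3, and Tsuji–Trost allylation by the π-prenyl palladium complex then takes place at C6 (the ring carbon between the two phenolate oxygens) through the unsubstituted allyl terminus, O-prenylation being reversible under the catalysis so that material funnels to the C-alkylated cyclohexadienone; the new quaternary centre is set by the chiral ligand in a palladium-catalysed asymmetric allylic dearomatization, and the antipodal ligand is used if the sense of induction is opposite.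

**Compound list**

1 | (1S,5S)-(−)-verbenone | CC1=CC(=O)[C@H]2C[C@@H]1C2(C)C | starting material
2 | 2-[(1S,3R)-3-acetyl-2,2-dimethylcyclobutyl]-2-oxoacetic acid | CC(=O)[C@@H]1C[C@H](C(=O)C(=O)O)C1(C)C | intermediate
3 | (1S,3R)-3-acetyl-2,2-dimethylcyclobutane-1-carboxylic acid (cis-pinononic acid) | CC(=O)[C@@H]1C[C@H](C(=O)O)C1(C)C | intermediate
4 | (1S,3S)-2,2-dimethyl-3-(prop-1-en-2-yl)cyclobutane-1-carboxylic acid | C=C(C)[C@@H]1C[C@H](C(=O)O)C1(C)C | intermediate
5 | [(1S,3S)-2,2-dimethyl-3-(prop-1-en-2-yl)cyclobutyl]methanol | C=C(C)[C@@H]1C[C@H](CO)C1(C)C | intermediate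
6 | (1S,3S)-2,2-dimethyl-3-(prop-1-en-2-yl)cyclobutane-1-carbaldehyde | C=C(C)[C@@H]1C[C@H](C=O)C1(C)C | intermediate
7 | flopropione, 1-(2,4,6-trihydroxyphenyl)propan-1-one | CCC(=O)c1c(O)cc(O)cc1O | starting material
8 | 1-[2-hydroxy-4,6-bis(methoxymethoxy)phenyl]propan-1-one | CCC(=O)c1c(O)cc(OCOC)cc1OCOC | intermediate
9 | 1-[2-ethoxy-4,6-bis(methoxymethoxy)phenyl]propan-1-one | CCC(=O)c1c(OCC)cc(OCOC)cc1OCOC | intermediate
10 | 1-(2-ethoxy-4,6-dihydroxyphenyl)propan-1-one | CCC(=O)c1c(O)cc(O)cc1OCC | intermediate
11 | ortho-quinone methide from 10 and 6 (exocyclic C=CH–cyclobutyl at the carbon between the two oxygens, alkene geometry not defined) | C=C(C)[C@@H]1C[C@H](C=C2C(O)=C(C(=O)CC)C(OCC)=CC2=O)C1(C)C | intermediate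
12 | 1-[6-ethoxy-2,4-dihydroxy-3-{[(1R,3S)-2,2-dimethyl-3-(prop-1-en-2-yl)cyclobutyl]methyl}phenyl]propan-1-one | C=C(C)[C@@H]1C[C@H](Cc2c(O)c(C(=O)CC)c(OCC)cc2O)C1(C)C | intermediate
13 | (E)-cinnamaldehyde | O=C/C=C/c1ccccc1 | starting material
14 | 1-[(4S)-5-ethoxy-2,7-dihydroxy-8-{[(1R,3S)-2,2-dimethyl-3-(prop-1-en-2-yl)cyclobutyl]methyl}-4-phenyl-3,4-dihydro-2H-chromen-6-yl]propan-1-one (lactol, both C2 epimers) | C=C(C)[C@@H]1C[C@H](Cc2c(O)c(C(=O)CC)c(OCC)c3c2OC(O)C[C@H]3c2ccccc2)C1(C)C | intermediate
15 | (4S)-5-ethoxy-7-hydroxy-8-{[(1R,3S)-2,2-dimethyl-3-(prop-1-en-2-yl)cyclobutyl]methyl}-4-phenyl-6-propanoyl-3,4-dihydro-2H-chromen-2-one | C=C(C)[C@@H]1C[C@H](Cc2c(O)c(C(=O)CC)c(OCC)c3c2OC(=O)C[C@H]3c2ccccc2)C1(C)C | intermediate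
16 | tert-butyl (4S)-5-ethoxy-8-{[(1R,3S)-2,2-dimethyl-3-(prop-1-en-2-yl)cyclobutyl]methyl}-2-oxo-4-phenyl-6-propanoyl-3,4-dihydro-2H-chromen-7-yl carbonate | C=C(C)[C@@H]1C[C@H](Cc2c(OC(=O)OC(C)(C)C)c(C(=O)CC)c(OCC)c3c2OC(=O)C[C@H]3c2ccccc2)C1(C)C | intermediate
17 | tert-butyl (4S)-5-ethoxy-8-{[(1R,3S)-2,2-dimethyl-3-(prop-1-en-2-yl)cyclobutyl]methyl}-2-oxo-4-phenyl-6-(4,4,4-trifluoro-2-methyl-3-oxobutanoyl)-3,4-dihydro-2H-chromen-7-yl carbonate (keto/enol mixture) | C=C(C)[C@@H]1C[C@H](Cc2c(OC(=O)OC(C)(C)C)c(C(=O)C(C)C(=O)C(F)(F)F)c(OCC)c3c2OC(=O)C[C@H]3c2ccccc2)C1(C)C | intermediate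
18 | tert-butyl (4S)-6-(2-diazopropanoyl)-5-ethoxy-8-{[(1R,3S)-2,2-dimethyl-3-(prop-1-en-2-yl)cyclobutyl]methyl}-2-oxo-4-phenyl-3,4-dihydro-2H-chromen-7-yl carbonate | C=C(C)[C@@H]1C[C@H](Cc2c(OC(=O)OC(C)(C)C)c(C(=O)C(C)=[N+]=[N-])c(OCC)c3c2OC(=O)C[C@H]3c2ccccc2)C1(C)C | intermediate
19 | tert-butyl (2R,3S,10S)-6-{[(1R,3S)-2,2-dimethyl-3-(prop-1-en-2-yl)cyclobutyl]methyl}-2,3-dimethyl-4,8-dioxo-10-phenyl-3,4,9,10-tetrahydro-2H,8H-pyrano[2,3-f]chromen-5-yl carbonate | C=C(C)[C@@H]1C[C@H](Cc2c(OC(=O)OC(C)(C)C)c3C(=O)[C@@H](C)[C@@H](C)Oc3c3c2OC(=O)C[C@H]3c2ccccc2)C1(C)C | intermediate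
20 | prenyl acetate, 3-methylbut-2-en-1-yl acetate | CC(=O)OCC=C(C)C | starting material
21 | trilithium salt of (3S)-3-[(2R,3S)-6-{[(1R,3S)-2,2-dimethyl-3-(prop-1-en-2-yl)cyclobutyl]methyl}-5,7-dihydroxy-2,3-dimethyl-4-oxo-3,4-dihydro-2H-chromen-8-yl]-3-phenylpropanoic acid | [Li+].[Li+].[Li+].C=C(C)[C@@H]1C[C@H](Cc2c([O-])c3C(=O)[C@@H](C)[C@@H](C)Oc3c([C@@H](CC(=O)[O-])c3ccccc3)c2[O-])C1(C)C | intermediate
22 | (3S)-3-[(2R,3S,6R)-6-{[(1R,3S)-2,2-dimethyl-3-(prop-1-en-2-yl)cyclobutyl]methyl}-4-hydroxy-2,3-dimethyl-6-(3-methylbut-2-en-1-yl)-5,7-dioxo-3,5,6,7-tetrahydro-2H-chromen-8-yl]-3-phenylpropanoic acid (CNP0328119.1) | C=C(C)[C@@H]1C[C@H](C[C@@]2(CC=C(C)C)C(=O)C3=C(O)[C@@H](C)[C@@H](C)OC3=C([C@@H](CC(=O)O)c3ccccc3)C2=O)C1(C)C | target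

**Totals**

Total step count: 14.
Longest linear sequence: 11 steps (steps 1–4, then 8–14, from verbenone); the flopropione branch (steps 5–7) joins at step 8.

**Steps most likely to fail**

Step 14. The ligand may discriminate poorly between the two faces of the prochiral C6 of the phloroglucinolate. Prenylation at C8 or at oxygen may fail to revert under the catalysis. Hydroxide may epimerize C3 before the phenolates have formed. Fallback, setting out from 19 and coming back at 22: 19 is hydrolysed with aqueous LiOH as in the main route to 21, and the stereocontrolling catalyst is given up. The trianion is C-prenylated without catalyst by prenyl bromide in the cold aqueous hydroxide/THF mixture (classical C-alkylation of phloroglucinolates), then acidified. This should give 22 together with its C6 epimer F1; the two are diastereomers and are separated by preparative reversed-phase HPLC.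

Step 13. The carbene may undergo 1,2-hydride shift to the vinyl ketone, may be diverted through the oxonium ylide to a benzofuranone by ethyl shift, or the chiral catalyst may oppose the bias of the substrate so that the cis-2R,3S isomer is not dominant. Fallback, setting out from 7 and coming back at 21; it builds the pyranone by condensation and hydrogenation instead of carbene insertion. Flopropione 7 is heated with Ac2O and NaOAc (Kostanecki–Robinson reaction) to give 5,7-diacetoxy-2,3-dimethyl-4H-chromen-4-one F2. Aqueous Na2CO3 in MeOH removes the acetates to give 5,7-dihydroxy-2,3-dimethyl-4H-chromen-4-one F3. Asymmetric syn-hydrogenation of the C2=C3 bond [Ru(cod)(2-methylallyl)2 with a chiral N-heterocyclic carbene ligand, H2] should give the cis compound (2R,3S)-5,7-dihydroxy-2,3-dimethylchroman-4-one F4. Reductive alkylation with 6 under the conditions of step 8 then places the cyclobutylmethyl group at C6, between the two hydroxyls, giving the C6-alkylated chromanone F5. Conjugate addition to 13 under the conditions of step 9 at the last free carbon C8 gives the lactol F6, and Ag2CO3 on Celite gives the 5-hydroxy lactone F7. Treatment of F7 with LiOH as in step 14 gives 21, from which the route continues.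

Step 9. The last free ring carbon, flanked by ethoxy and hydroxyl on an acyl-deactivated arene, may add too slowly to the iminium ion. 1,2-Addition with chromene formation may compete, and reversibility may erode the enantiomeric purity. Fallback, setting out from 12 and coming back at 15; the ring is closed first and the benzylic centre is set afterwards. The non-chelated hydroxyl of 12 is esterified with propiolic acid (DCC, DMAP) to the aryl propiolate F8. Gold-catalysed intramolecular hydroarylation (Ph3PAuNTf2, 1,2-dichloroethane) closes the 4-unsubstituted coumarin F9. Hayashi–Miyaura conjugate addition of PhB(OH)2 [Rh(acac)(C2H4)2, (S)-SEGPHOS, dioxane/H2O, 60 °C] then delivers the 4S lactone 15.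

**Further compounds**

F1 | step 14 | C6 epimer of 22, (3S)-3-[(2R,3S,6S)-6-{[(1R,3S)-2,2-dimethyl-3-(prop-1-en-2-yl)cyclobutyl]methyl}-4-hydroxy-2,3-dimethyl-6-(3-methylbut-2-en-1-yl)-5,7-dioxo-3,5,6,7-tetrahydro-2H-chromen-8-yl]-3-phenylpropanoic acid | C=C(C)[C@@H]1C[C@H](C[C@]2(CC=C(C)C)C(=O)C3=C(O)[C@@H](C)[C@@H](C)OC3=C([C@@H](CC(=O)O)c3ccccc3)C2=O)C1(C)C
F2 | step 13 | 5,7-diacetoxy-2,3-dimethyl-4H-chromen-4-one | CC(=O)Oc1cc(OC(C)=O)c2c(c1)oc(C)c(C)c2=O
F3 | step 13 | 5,7-dihydroxy-2,3-dimethyl-4H-chromen-4-one | Cc1oc2cc(O)cc(O)c2c(=O)c1C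
F4 | step 13 | (2R,3S)-5,7-dihydroxy-2,3-dimethylchroman-4-one | Oc1cc(O)c2C(=O)[C@@H](C)[C@@H](C)Oc2c1
F5 | step 13 | (2R,3S)-6-{[(1R,3S)-2,2-dimethyl-3-(prop-1-en-2-yl)cyclobutyl]methyl}-5,7-dihydroxy-2,3-dimethylchroman-4-one | C=C(C)[C@@H]1C[C@H](Cc2c(O)c3C(=O)[C@@H](C)[C@@H](C)Oc3cc2O)C1(C)C
F6 | step 13 | (2R,3S,10S)-6-{[(1R,3S)-2,2-dimethyl-3-(prop-1-en-2-yl)cyclobutyl]methyl}-5,8-dihydroxy-2,3-dimethyl-10-phenyl-2,3,9,10-tetrahydro-4H,8H-pyrano[2,3-f]chromen-4-one (lactol, both C8 epimers) | C=C(C)[C@@H]1C[C@H](Cc2c(O)c3C(=O)[C@@H](C)[C@@H](C)Oc3c3c2OC(O)C[C@H]3c2ccccc2)C1(C)C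
F7 | step 13 | (2R,3S,10S)-6-{[(1R,3S)-2,2-dimethyl-3-(prop-1-en-2-yl)cyclobutyl]methyl}-5-hydroxy-2,3-dimethyl-10-phenyl-2,3,9,10-tetrahydro-4H,8H-pyrano[2,3-f]chromene-4,8-dione | C=C(C)[C@@H]1C[C@H](Cc2c(O)c3C(=O)[C@@H](C)[C@@H](C)Oc3c3c2OC(=O)C[C@H]3c2ccccc2)C1(C)C
F8 | step 9 | 5-ethoxy-2-{[(1R,3S)-2,2-dimethyl-3-(prop-1-en-2-yl)cyclobutyl]methyl}-3-hydroxy-4-propanoylphenyl prop-2-ynoate | C=C(C)[C@@H]1C[C@H](Cc2c(O)c(C(=O)CC)c(OCC)cc2OC(=O)C#C)C1(C)C
F9 | step 9 | 5-ethoxy-7-hydroxy-8-{[(1R,3S)-2,2-dimethyl-3-(prop-1-en-2-yl)cyclobutyl]methyl}-6-propanoyl-2H-chromen-2-one | C=C(C)[C@@H]1C[C@H](Cc2c(O)c(C(=O)CC)c(OCC)c3c2OC(=O)C=C3)C1(C)C
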